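## Retrosynthetic overview

1. Both rings are formed last and together: one intramolecular Diels–Alder reaction of an all-E linear 5-oxo-pentaenoic acid closes the cyclohexene and the cyclopentanone (chain bonds C3–C7 and C2–C10, four stereocentres), run under a new boronic acid catalysis of the free acid.
2. The keto acid comes from its C5 alcohol, assembled at C8–C9 by Stille coupling of a C1–C8 vinyl iodide acid with a C9–C14 trienyl stannane.
3. The vinyl iodide acid comes from an auxiliary-controlled vinylogous Mukaiyama aldol (C4–C5 bond, sets the ethyl-bearing centre) on an iodo-enal made from the Roche ester (source of the methyl-bearing centre).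
4. The stannane comes from ethyl 3-oxopentanoate and styrylboronic acid by E-enol triflate/Suzuki coupling, Colvin alkyne synthesis and zirconium-catalysed carboalumination.

Assumption: (E)-2-ethylhex-2-enoic acid is bought as the pure E isomer, and the diethyl ketene N,O-acetal made from it follows the facial rule of its dimethyl parent (attack anti to the isopropyl group).

## Route

Step 1
Reactants: 1 methyl (R)-3-hydroxy-2-methylpropanoate
Product: 2 methyl (R)-3-[(tert-butyldimethylsilyl)oxy]-2-methylpropanoate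
Conditions: TBSCl, imidazole, DMF, 0 °C → rt
Reagents that add atoms: tert-butyldimethylsilyl chloride, CC(C)(C)[Si](C)(C)Cl
Why: Imidazole-promoted O-silylation of the primary alcohol (silyl ether protection); the stereocentre is not involved.

Step 2
Reactants: 2 methyl (R)-3-[(tert-butyldimethylsilyl)oxy]-2-methylpropanoate
Product: 3 (R)-3-[(tert-butyldimethylsilyl)oxy]-2-methylpropanal
Conditions: i-Bu2AlH (1.05 equiv), CH2Cl2, −78 °C; aq. potassium sodium tartrate
Reagents that add atoms: none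
Why: Partial ester reduction, in which the tetrahedral aluminium hemiacetal survives at −78 °C and releases the aldehyde only on work-up, so over-reduction and α-epimerisation are avoided when 3 is used at once.

Step 3
Reactants: 3 (R)-3-[(tert-butyldimethylsilyl)oxy]-2-methylpropanal
Product: 4 (S)-tert-butyl[(4,4-dibromo-2-methylbut-3-en-1-yl)oxy]dimethylsilane
Conditions: CBr4, PPh3, Zn, CH2Cl2, rt; then 3, 0 °C → rt
Reagents that add atoms: carbon tetrabromide, BrC(Br)(Br)Br
Why: Corey–Fuchs dibromo-olefination (Wittig type) under neutral zinc-buffered conditions leaves the α-stereocentre and the silyl ether untouched (the descriptor changes by priority only).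

Step 4
Reactants: 4 (S)-tert-butyl[(4,4-dibromo-2-methylbut-3-en-1-yl)oxy]dimethylsilane
Product: 6 (S)-tert-butyldimethyl[(2-methylpent-3-yn-1-yl)oxy]silane, via lithium acetylide 5 (not isolated)
Conditions: n-BuLi (2.2 equiv), THF, −78 → 0 °C; then MeI, −78 °C → rt
Reagents that add atoms: iodomethane, CI
Why: Second stage of the Corey–Fuchs alkyne synthesis (Br/Li exchange, Fritsch–Buttenberg–Wiechell rearrangement) followed by C-methylation of the acetylide, conditions under which the propargylic centre is not deprotonated.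

Step 5
Reactants: 6 (S)-tert-butyldimethyl[(2-methylpent-3-yn-1-yl)oxy]silane
Product: 8 (S,E)-tert-butyl[(4-iodo-2-methylpent-3-en-1-yl)oxy]dimethylsilane, via alkenylzirconocene chloride 7 (not isolated)
Conditions: Cp2Zr(H)Cl (2.2 equiv), THF, 50 °C; then I2, THF, 0 °C
Reagents that add atoms: iodine, II
Why: Hydrozirconation–iodination, in which syn addition under thermodynamic regiocontrol puts zirconium on the alkyne carbon next to the methyl group and iodinolysis with retention gives the E 2-iodoalkene.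

Step 6
Reactants: 8 (S,E)-tert-butyl[(4-iodo-2-methylpent-3-en-1-yl)oxy]dimethylsilane
Product: 9 (S,E)-4-iodo-2-methylpent-3-en-1-ol
Conditions: CSA (10 mol %), MeOH/CH2Cl2, 0 °C → rt
Reagents that add atoms: none
Why: Acid-catalysed methanolysis of the primary silyl ether (silyl ether cleavage), to which the vinyl iodide is inert.

Step 7
Reactants: 9 (S,E)-4-iodo-2-methylpent-3-en-1-ol
Product: 10 (S,E)-4-iodo-2-methylpent-3-enal
Conditions: Dess–Martin periodinane, NaHCO3, CH2Cl2, 0 °C; used crude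
Reagents that add atoms: none
Why: Buffered Dess–Martin oxidation gives the α-chiral β,γ-unsaturated aldehyde without base, and A(1,3) strain with the cis methyl group disfavours enolisation, so it is carried on without racemisation.

Step 8
Reactants: 11 (E)-2-ethylhex-2-enoic acid; 12 (S)-4-isopropyloxazolidin-2-one
Product: 14 (S)-3-[(E)-2-ethylhex-2-enoyl]-4-isopropyloxazolidin-2-one, via mixed pivalic anhydride 13 (not isolated)
Conditions: PivCl, Et3N, THF, −20 °C; then LiCl, 12, rt
Reagents that add atoms: none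
Why: N-Acylation of the oxazolidinone through the mixed pivalic anhydride with LiCl activation, where attack occurs at the less hindered enoyl carbonyl and the alkene geometry is kept.

Step 9
Reactants: 14 (S)-3-[(E)-2-ethylhex-2-enoyl]-4-isopropyloxazolidin-2-one
Product: 16 (S)-3-[(1E,3E)-1-[(tert-butyldimethylsilyl)oxy]-2-ethylhexa-1,3-dien-1-yl]-4-isopropyloxazolidin-2-one, via sodium dienolate 15 (not isolated)
Conditions: NaN(SiMe3)2, THF, −78 °C; then TBSCl, −78 °C → rt
Reagents that add atoms: tert-butyldimethylsilyl chloride, CC(C)(C)[Si](C)(C)Cl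
Why: Kinetic γ-deprotonation of the s-trans enoyl imide and O-silylation of the extended dienolate give the E,E vinylketene silyl N,O-acetal, in which the oxazolidinone ring stands perpendicular to the diene.

Step 10
Reactants: 10 (S,E)-4-iodo-2-methylpent-3-enal; 16 (S)-3-[(1E,3E)-1-[(tert-butyldimethylsilyl)oxy]-2-ethylhexa-1,3-dien-1-yl]-4-isopropyloxazolidin-2-one
Product: 17 (S)-3-[(2E,4S,5R,6S,7E)-2,4-diethyl-5-hydroxy-8-iodo-6-methylnona-2,7-dienoyl]-4-isopropyloxazolidin-2-one
Conditions: TiCl4 (1.0 equiv), CH2Cl2, −78 → −40 °C; 16 (1.5 equiv)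
Reagents that add atoms: none
Why: Kobayashi-type vinylogous Mukaiyama aldol, in which the TiCl4-bound aldehyde attacks the γ-carbon from the face opposite the isopropyl group (sets C4 as S), the open transition state gives the 4,5-anti relationship (C5 R, also the Felkin sense for the C6 centre, a matched pair), and the E-enoyl unit forms at the same time.

Step 11
Reactants: 17 (S)-3-[(2E,4S,5R,6S,7E)-2,4-diethyl-5-hydroxy-8-iodo-6-methylnona-2,7-dienoyl]-4-isopropyloxazolidin-2-one
Product: 19 (2E,4S,5R,6S,7E)-2,4-diethyl-5-hydroxy-8-iodo-6-methylnona-2,7-dienoic acid, via peroxy acid 18 (not isolated)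
Conditions: LiOH, 30% H2O2, THF/H2O, 0 °C; then aq. Na2SO3; aq. HCl to pH 3
Reagents that add atoms: hydrogen peroxide, OO
Why: Evans auxiliary cleavage, in which hydroperoxide attacks the exocyclic imide carbonyl selectively and sulfite reduces the peracid, while the weakly acidic γ-centre C4 and the vinyl iodide are untouched.

Step 12
Reactants: 20 ethyl 3-oxopentanoate
Product: 21 ethyl (E)-3-{[(trifluoromethyl)sulfonyl]oxy}pent-2-enoate
Conditions: Tf2O, aq. Me4NOH, hexanes, 5 °C
Reagents that add atoms: trifluoromethanesulfonic anhydride, O=S(=O)(OS(=O)(=O)C(F)(F)F)C(F)(F)F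
Why: Stereoselective enol triflate formation, in which the non-chelated tetramethylammonium enolate adopts the dipole-minimised E geometry and is O-triflated with the triflate trans to the ester.

Step 13
Reactants: 21 ethyl (E)-3-{[(trifluoromethyl)sulfonyl]oxy}pent-2-enoate; 22 (E)-(2-phenylethenyl)boronic acid
Product: 23 ethyl (2E,4E)-3-ethyl-5-phenylpenta-2,4-dienoate
Conditions: Pd(PPh3)4 (3 mol %), K3PO4, THF/H2O, 60 °C
Reagents that add atoms: none
Why: Suzuki–Miyaura coupling of the activated β-triflyloxy enoate with retention of both alkene geometries, which places the styryl group trans to the ester.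

Step 14
Reactants: 23 ethyl (2E,4E)-3-ethyl-5-phenylpenta-2,4-dienoate
Product: 24 (2E,4E)-3-ethyl-5-phenylpenta-2,4-dien-1-ol
Conditions: i-Bu2AlH (2.2 equiv), CH2Cl2, −78 → 0 °C; aq. potassium sodium tartrate
Reagents that add atoms: none
Why: Clean 1,2-reduction of the conjugated ester to the allylic alcohol by the aluminium hydride (ester reduction) without touching the diene.

Step 15
Reactants: 24 (2E,4E)-3-ethyl-5-phenylpenta-2,4-dien-1-ol
Product: 25 (2E,4E)-3-ethyl-5-phenylpenta-2,4-dienal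
Conditions: MnO2, CH2Cl2, rt
Reagents that add atoms: none
Why: Chemoselective MnO2 oxidation of the allylic alcohol, neutral and without E/Z isomerisation.

Step 16
Reactants: 25 (2E,4E)-3-ethyl-5-phenylpenta-2,4-dienal
Product: 26 [(1E,3E)-3-ethylhexa-1,3-dien-5-yn-1-yl]benzene
Conditions: TMSCHN2, n-BuLi, THF, −78 °C; then 25, −78 °C → rt
Reagents that add atoms: (trimethylsilyl)diazomethane, C[Si](C)(C)C=[N+]=[N-]
Why: Colvin rearrangement (1,2-addition of lithiated silyldiazomethane, Peterson-type elimination, 1,2-hydride shift of the alkylidene carbene) gives the terminal alkyne and avoids the methanol conjugate addition that troubles enals in basic methanolic homologations.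

Step 17
Reactants: 26 [(1E,3E)-3-ethylhexa-1,3-dien-5-yn-1-yl]benzene
Product: 28 [(1E,3E,5E)-3-ethyl-6-iodo-5-methylhexa-1,3,5-trien-1-yl]benzene, via alkenylalane 27 (not isolated)
Conditions: Me3Al (2.5 equiv), Cp2ZrCl2 (25 mol %), CH2Cl2, 0 °C → rt; then I2, THF, −30 °C
Reagents that add atoms: trimethylaluminium, C[Al](C)C; iodine, II
Why: Negishi zirconium-catalysed carboalumination adds methyl and aluminium syn across the terminal alkyne with aluminium on the terminal carbon, and iodinolysis with retention gives the E trisubstituted iodide.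

Step 18
Reactants: 28 [(1E,3E,5E)-3-ethyl-6-iodo-5-methylhexa-1,3,5-trien-1-yl]benzene
Product: 30 tributyl[(1E,3E,5E)-4-ethyl-2-methyl-6-phenylhexa-1,3,5-trien-1-yl]stannane, via alkenyllithium 29 (not isolated)
Conditions: t-BuLi (2.1 equiv), Et2O, −78 °C; then Bu3SnCl, −78 °C → rt
Reagents that add atoms: tributyltin chloride, CCCC[Sn](Cl)(CCCC)CCCC
Why: Iodine–lithium exchange and stannylation of the alkenyllithium both proceed with retention at the sp2 carbon (halogen–metal exchange).

Step 19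
Reactants: 19 (2E,4S,5R,6S,7E)-2,4-diethyl-5-hydroxy-8-iodo-6-methylnona-2,7-dienoic acid; 30 tributyl[(1E,3E,5E)-4-ethyl-2-methyl-6-phenylhexa-1,3,5-trien-1-yl]stannane
Product: 31 (2E,4S,5R,6S,7E,9E,11E,13E)-2,4,12-triethyl-5-hydroxy-6,8,10-trimethyl-14-phenyltetradeca-2,7,9,11,13-pentaenoic acid
Conditions: Pd2(dba)3 (5 mol %), AsPh3 (40 mol %), i-Pr2NEt, NMP, 40 °C, dark
Reagents that add atoms: none
Why: Stille coupling joins C8 and C9 with retention at both alkenyl carbons under neutral conditions that tolerate the free alcohol and the amine-buffered carboxylic acid, giving the all-E tetraene.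

Step 20
Reactants: 31 (2E,4S,5R,6S,7E,9E,11E,13E)-2,4,12-triethyl-5-hydroxy-6,8,10-trimethyl-14-phenyltetradeca-2,7,9,11,13-pentaenoic acid
Product: 32 (2E,4S,6S,7E,9E,11E,13E)-2,4,12-triethyl-6,8,10-trimethyl-5-oxo-14-phenyltetradeca-2,7,9,11,13-pentaenoic acid
Conditions: Dess–Martin periodinane, NaHCO3, CH2Cl2, 0 °C; used at once
Reagents that add atoms: none
Why: Buffered Dess–Martin oxidation of the secondary alcohol gives the doubly β,γ-unsaturated ketone without acid or strong base, so C4 and C6 keep their configuration and the alkenes stay out of conjugation.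

Step 21
Reactants: 32 (2E,4S,6S,7E,9E,11E,13E)-2,4,12-triethyl-6,8,10-trimethyl-5-oxo-14-phenyltetradeca-2,7,9,11,13-pentaenoic acid
Product: 33 (1S,3S,3aR,4R,5R,7aR)-3,4-diethyl-5-[(1E,3E)-2-ethyl-4-phenylbuta-1,3-dien-1-yl]-1,5,7-trimethyl-2-oxo-2,3,3a,4,5,7a-hexahydro-1H-indene-4-carboxylic acid (CNP0268209.1)
Conditions: 2-bromophenylboronic acid (20 mol %), 4 Å molecular sieves, CH2Cl2, 25 °C
Reagents that add atoms: none
Why: Proposed new method: an electron-poor ortho-halo arylboronic acid should condense reversibly with the free acid of 32 to a monoacyloxyboronate whose boron-activated, LUMO-lowered enoate undergoes the type 1 intramolecular Diels–Alder reaction at 25 °C; the activated carboxyl sits endo and the three-atom keto tether exo (trans ring fusion, adjacent quaternary C4 and C5 of 33), while C4–H and C6–H of the chain of 32 eclipse the C2-ethyl and C8-methyl groups to avoid A(1,3) strain, which fixes the dienophile and diene faces and so sets C3a, C4, C5 and C7a of 33 relative to the two centres carried from 32, and acyl exchange with fresh 32 frees the hindered product acid and turns the catalyst over; the closest known reactions are the boronic-acid-catalysed intermolecular Diels–Alder reaction of acrylic acid and the thermal intramolecular Diels–Alder reaction of 1,3,8-nonatriene esters, neither shown for an intramolecular case, an α,β-dialkylacrylic acid or the formation of two adjacent quaternary carbons.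

## Compound list

1 | methyl (R)-3-hydroxy-2-methylpropanoate | COC(=O)[C@H](C)CO | starting material
2 | methyl (R)-3-[(tert-butyldimethylsilyl)oxy]-2-methylpropanoate | COC(=O)[C@H](C)CO[Si](C)(C)C(C)(C)C | intermediate
3 | (R)-3-[(tert-butyldimethylsilyl)oxy]-2-methylpropanal | O=C[C@H](C)CO[Si](C)(C)C(C)(C)C | intermediate
4 | (S)-tert-butyl[(4,4-dibromo-2-methylbut-3-en-1-yl)oxy]dimethylsilane | BrC(Br)=C[C@H](C)CO[Si](C)(C)C(C)(C)C | intermediate
5 | [(3S)-4-[(tert-butyldimethylsilyl)oxy]-3-methylbut-1-yn-1-yl]lithium | [Li]C#C[C@H](C)CO[Si](C)(C)C(C)(C)C | intermediate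
6 | (S)-tert-butyldimethyl[(2-methylpent-3-yn-1-yl)oxy]silane | CC#C[C@H](C)CO[Si](C)(C)C(C)(C)C | intermediate
7 | chlorobis(cyclopentadienyl)[(2E,4S)-5-[(tert-butyldimethylsilyl)oxy]-4-methylpent-2-en-2-yl]zirconium | Cl[Zr](C1C=CC=C1)(C1C=CC=C1)/C(C)=C/[C@H](C)CO[Si](C)(C)C(C)(C)C | intermediate
8 | (S,E)-tert-butyl[(4-iodo-2-methylpent-3-en-1-yl)oxy]dimethylsilane | I/C(C)=C/[C@H](C)CO[Si](C)(C)C(C)(C)C | intermediate
9 | (S,E)-4-iodo-2-methylpent-3-en-1-ol | I/C(C)=C/[C@H](C)CO | intermediate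
10 | (S,E)-4-iodo-2-methylpent-3-enal | I/C(C)=C/[C@H](C)C=O | intermediate
11 | (E)-2-ethylhex-2-enoic acid | CCC/C=C(CC)/C(=O)O | starting material
12 | (S)-4-isopropyloxazolidin-2-one | CC(C)[C@H]1COC(=O)N1 | starting material
13 | (E)-2-ethylhex-2-enoic pivalic anhydride | CCC/C=C(CC)/C(=O)OC(=O)C(C)(C)C | intermediate
14 | (S)-3-[(E)-2-ethylhex-2-enoyl]-4-isopropyloxazolidin-2-one | CCC/C=C(CC)/C(=O)N1[C@@H](C(C)C)COC1=O | intermediate
15 | sodium (1E,3E)-2-ethyl-1-[(S)-4-isopropyl-2-oxooxazolidin-3-yl]hexa-1,3-dien-1-olate | CC/C=C/C(CC)=C(/[O-])N1[C@@H](C(C)C)COC1=O.[Na+] | intermediate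
16 | (S)-3-[(1E,3E)-1-[(tert-butyldimethylsilyl)oxy]-2-ethylhexa-1,3-dien-1-yl]-4-isopropyloxazolidin-2-one | CC/C=C/C(CC)=C(/O[Si](C)(C)C(C)(C)C)N1[C@@H](C(C)C)COC1=O | intermediate
17 | (S)-3-[(2E,4S,5R,6S,7E)-2,4-diethyl-5-hydroxy-8-iodo-6-methylnona-2,7-dienoyl]-4-isopropyloxazolidin-2-one | CC(C)[C@H]1COC(=O)N1C(=O)/C(CC)=C/[C@H](CC)[C@H](O)[C@@H](C)/C=C(C)/I | intermediate
18 | (2E,4S,5R,6S,7E)-2,4-diethyl-5-hydroxy-8-iodo-6-methylnona-2,7-dieneperoxoic acid | OOC(=O)/C(CC)=C/[C@H](CC)[C@H](O)[C@@H](C)/C=C(C)/I | intermediate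
19 | (2E,4S,5R,6S,7E)-2,4-diethyl-5-hydroxy-8-iodo-6-methylnona-2,7-dienoic acid | OC(=O)/C(CC)=C/[C@H](CC)[C@H](O)[C@@H](C)/C=C(C)/I | intermediate
20 | ethyl 3-oxopentanoate | CCOC(=O)CC(=O)CC | starting material
21 | ethyl (E)-3-{[(trifluoromethyl)sulfonyl]oxy}pent-2-enoate | CCOC(=O)/C=C(CC)/OS(=O)(=O)C(F)(F)F | intermediate
22 | (E)-(2-phenylethenyl)boronic acid | OB(O)/C=C/c1ccccc1 | starting material
23 | ethyl (2E,4E)-3-ethyl-5-phenylpenta-2,4-dienoate | CCOC(=O)/C=C(CC)/C=C/c1ccccc1 | intermediate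
24 | (2E,4E)-3-ethyl-5-phenylpenta-2,4-dien-1-ol | OC/C=C(CC)/C=C/c1ccccc1 | intermediate
25 | (2E,4E)-3-ethyl-5-phenylpenta-2,4-dienal | O=C/C=C(CC)/C=C/c1ccccc1 | intermediate
26 | [(1E,3E)-3-ethylhexa-1,3-dien-5-yn-1-yl]benzene | C#C/C=C(CC)/C=C/c1ccccc1 | intermediate
27 | dimethyl[(1E,3E,5E)-4-ethyl-2-methyl-6-phenylhexa-1,3,5-trien-1-yl]alane | C[Al](C)/C=C(C)/C=C(CC)/C=C/c1ccccc1 | intermediate
28 | [(1E,3E,5E)-3-ethyl-6-iodo-5-methylhexa-1,3,5-trien-1-yl]benzene | I/C=C(C)/C=C(CC)/C=C/c1ccccc1 | intermediate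
29 | [(1E,3E,5E)-4-ethyl-2-methyl-6-phenylhexa-1,3,5-trien-1-yl]lithium | [Li]/C=C(C)/C=C(CC)/C=C/c1ccccc1 | intermediate
30 | tributyl[(1E,3E,5E)-4-ethyl-2-methyl-6-phenylhexa-1,3,5-trien-1-yl]stannane | CCCC[Sn](CCCC)(CCCC)/C=C(C)/C=C(CC)/C=C/c1ccccc1 | intermediate
31 | (2E,4S,5R,6S,7E,9E,11E,13E)-2,4,12-triethyl-5-hydroxy-6,8,10-trimethyl-14-phenyltetradeca-2,7,9,11,13-pentaenoic acid | OC(=O)/C(CC)=C/[C@H](CC)[C@H](O)[C@@H](C)/C=C(C)/C=C(C)/C=C(CC)/C=C/c1ccccc1 | intermediate
32 | (2E,4S,6S,7E,9E,11E,13E)-2,4,12-triethyl-6,8,10-trimethyl-5-oxo-14-phenyltetradeca-2,7,9,11,13-pentaenoic acid | OC(=O)/C(CC)=C/[C@H](CC)C(=O)[C@@H](C)/C=C(C)/C=C(C)/C=C(CC)/C=C/c1ccccc1 | intermediate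
33 | (1S,3S,3aR,4R,5R,7aR)-3,4-diethyl-5-[(1E,3E)-2-ethyl-4-phenylbuta-1,3-dien-1-yl]-1,5,7-trimethyl-2-oxo-2,3,3a,4,5,7a-hexahydro-1H-indene-4-carboxylic acid | CCC(/C=C/c1ccccc1)=C\[C@@]1(C)C=C(C)[C@@H]2[C@H]([C@H](CC)C(=O)[C@H]2C)[C@@]1(CC)C(=O)O | target

## Step count and risks

Total step count: 21. Longest linear sequence: 12 steps (steps 1–7, 10, 11, 19, 20, 21, from 1 to 33).

Three steps most likely to fail:

**Step 21 (proposed boronic-acid-catalysed cycloaddition).** The catalyst may not engage the hindered α,β-dialkyl enoic acid, or 32 may isomerise before it cyclises. The fallback uses known chemistry, sets out from 31 and comes back at 33. O-Allylation of the carboxylate of 31 (allyl bromide, K2CO3, DMF) gives prop-2-en-1-yl (2E,4S,5R,6S,7E,9E,11E,13E)-2,4,12-triethyl-5-hydroxy-6,8,10-trimethyl-14-phenyltetradeca-2,7,9,11,13-pentaenoate F1. Dess–Martin oxidation gives the corresponding 5-oxo allyl ester F2. Heating F2 in toluene at 90 °C with BHT effects the thermal type 1 intramolecular Diels–Alder reaction of the ester-activated triene, through the same A(1,3)-controlled ester-endo transition state, to the bicyclic allyl ester of 33, F3. Deallylation with Pd(PPh3)4 and morpholine in THF (zerovalent palladium π-allyl transfer, no acid or base that could epimerise C1 or C3) returns 33.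

**Step 10 (vinylogous Mukaiyama aldol).** The diethyl homologue of the usual dimethyl ketene N,O-acetal is untested, the facial sense rests on the stated assumption, and aldehyde 10 is epimerisable. The fallback sets out from 10 and comes back at 32.
- Evans syn-aldol of 10 with the dibutylboron Z-enolate of (R)-4-benzyl-3-butanoyloxazolidin-2-one (Bu2BOTf, i-Pr2NEt, CH2Cl2, −78 → 0 °C) sets the ethyl-bearing centre with the known auxiliary-controlled sense and gives (R)-4-benzyl-3-[(2R,3S,4S,5E)-2-ethyl-3-hydroxy-6-iodo-4-methylhept-5-enoyl]oxazolidin-2-one F4. Its carbinol configuration does not matter because that carbon becomes the ketone.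
- TESOTf and 2,6-lutidine give the triethylsilyl ether F5.
- LiBH4 (THF/MeOH) removes the auxiliary to give (2S,3S,4S,5E)-2-ethyl-6-iodo-4-methyl-3-[(triethylsilyl)oxy]hept-5-en-1-ol F6.
- Dess–Martin oxidation gives the aldehyde F7.
- Wittig olefination with 2-(trimethylsilyl)ethyl 2-(triphenylphosphoranylidene)butanoate (toluene, 60 °C) gives 2-(trimethylsilyl)ethyl (2E,4S,5S,6S,7E)-2,4-diethyl-8-iodo-6-methyl-5-[(triethylsilyl)oxy]nona-2,7-dienoate F8.
- Bu4NF in THF removes the silyl ether and the silylethyl ester together to give (2E,4S,5S,6S,7E)-2,4-diethyl-5-hydroxy-8-iodo-6-methylnona-2,7-dienoic acid F9, the C5 epimer of 19.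
- Stille coupling with 30 under the step 19 conditions gives the C5 epimer of 31, (2E,4S,5S,6S,7E,9E,11E,13E)-2,4,12-triethyl-5-hydroxy-6,8,10-trimethyl-14-phenyltetradeca-2,7,9,11,13-pentaenoic acid F10.
- Dess–Martin oxidation of F10 returns 32.

**Step 19 (Stille coupling).** Two trisubstituted alkenyl partners are joined, and the free acid can protodestannylate the sensitive trienyl stannane. The fallback sets out from 28 and 19 and comes back at 31. Iodine–lithium exchange on 28 (t-BuLi, Et2O, −78 °C) and quench with 2-isopropoxy-4,4,5,5-tetramethyl-1,3,2-dioxaborolane gives 2-[(1E,3E,5E)-4-ethyl-2-methyl-6-phenylhexa-1,3,5-trien-1-yl]-4,4,5,5-tetramethyl-1,3,2-dioxaborolane F11. Suzuki–Miyaura coupling of F11 with 19 (Pd(PPh3)4, TlOEt, THF/H2O, rt) forms the same C8–C9 bond by base-promoted boron-to-palladium transmetallation with a protodemetallation-resistant partner and returns 31.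

Further compounds

F1 | step 21 | prop-2-en-1-yl (2E,4S,5R,6S,7E,9E,11E,13E)-2,4,12-triethyl-5-hydroxy-6,8,10-trimethyl-14-phenyltetradeca-2,7,9,11,13-pentaenoate | C=CCOC(=O)/C(CC)=C/[C@H](CC)[C@H](O)[C@@H](C)/C=C(C)/C=C(C)/C=C(CC)/C=C/c1ccccc1
F2 | step 21 | prop-2-en-1-yl (2E,4S,6S,7E,9E,11E,13E)-2,4,12-triethyl-6,8,10-trimethyl-5-oxo-14-phenyltetradeca-2,7,9,11,13-pentaenoate | C=CCOC(=O)/C(CC)=C/[C@H](CC)C(=O)[C@@H](C)/C=C(C)/C=C(C)/C=C(CC)/C=C/c1ccccc1
F3 | step 21 | prop-2-en-1-yl (1S,3S,3aR,4R,5R,7aR)-3,4-diethyl-5-[(1E,3E)-2-ethyl-4-phenylbuta-1,3-dien-1-yl]-1,5,7-trimethyl-2-oxo-2,3,3a,4,5,7a-hexahydro-1H-indene-4-carboxylate | CCC(/C=C/c1ccccc1)=C\[C@@]1(C)C=C(C)[C@@H]2[C@H]([C@H](CC)C(=O)[C@H]2C)[C@@]1(CC)C(=O)OCC=C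
F4 | step 10 | (R)-4-benzyl-3-[(2R,3S,4S,5E)-2-ethyl-3-hydroxy-6-iodo-4-methylhept-5-enoyl]oxazolidin-2-one | O=C(N1[C@H](Cc2ccccc2)COC1=O)[C@H](CC)[C@@H](O)[C@@H](C)/C=C(C)/I
F5 | step 10 | (R)-4-benzyl-3-[(2R,3S,4S,5E)-2-ethyl-6-iodo-4-methyl-3-[(triethylsilyl)oxy]hept-5-enoyl]oxazolidin-2-one | O=C(N1[C@H](Cc2ccccc2)COC1=O)[C@H](CC)[C@@H](O[Si](CC)(CC)CC)[C@@H](C)/C=C(C)/I
F6 | step 10 | (2S,3S,4S,5E)-2-ethyl-6-iodo-4-methyl-3-[(triethylsilyl)oxy]hept-5-en-1-ol | OC[C@H](CC)[C@@H](O[Si](CC)(CC)CC)[C@@H](C)/C=C(C)/I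
F7 | step 10 | (2R,3S,4S,5E)-2-ethyl-6-iodo-4-methyl-3-[(triethylsilyl)oxy]hept-5-enal | O=C[C@H](CC)[C@@H](O[Si](CC)(CC)CC)[C@@H](C)/C=C(C)/I
F8 | step 10 | 2-(trimethylsilyl)ethyl (2E,4S,5S,6S,7E)-2,4-diethyl-8-iodo-6-methyl-5-[(triethylsilyl)oxy]nona-2,7-dienoate | C[Si](C)(C)CCOC(=O)/C(CC)=C/[C@H](CC)[C@@H](O[Si](CC)(CC)CC)[C@@H](C)/C=C(C)/I
F9 | step 10 | (2E,4S,5S,6S,7E)-2,4-diethyl-5-hydroxy-8-iodo-6-methylnona-2,7-dienoic acid | OC(=O)/C(CC)=C/[C@H](CC)[C@@H](O)[C@@H](C)/C=C(C)/I
F10 | step 10 | (2E,4S,5S,6S,7E,9E,11E,13E)-2,4,12-triethyl-5-hydroxy-6,8,10-trimethyl-14-phenyltetradeca-2,7,9,11,13-pentaenoic acid | OC(=O)/C(CC)=C/[C@H](CC)[C@@H](O)[C@@H](C)/C=C(C)/C=C(C)/C=C(CC)/C=C/c1ccccc1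
F11 | step 19 | 2-[(1E,3E,5E)-4-ethyl-2-methyl-6-phenylhexa-1,3,5-trien-1-yl]-4,4,5,5-tetramethyl-1,3,2-dioxaborolane | CC1(C)OB(/C=C(C)/C=C(CC)/C=C/c2ccccc2)OC1(C)C
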